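**Retrosynthetic overview**

- The target is reached from a 6β,7α-diol by 7-O-acylation, 6-O-acetylation and ester deprotection; the diol comes from a trans-fused 6-oxo-7,7-dimethoxy bicycle by C6 reduction, ketal hydrolysis and hydroxyl-directed C7 reduction.
- That bicycle is disconnected at C1–C10: ring A is closed last by an enantioselective 6-endo radical conjugate cyclisation of an achiral o-quinone monoketal, itself made by oxidative dearomatisation of a hexasubstituted 2-methoxyphenol.
- Enabling feature: ring B carries oxygen on the adjacent C6 and C7 next to the C8=C9 double bond, so it is a catechol at a reduced oxidation level. In the derived dienone C6(=O)–C5=C10–C9=C8–C7(OMe)2 the methyl-bearing C10 is the β-carbon, and C5, which holds the C4–C3–C2–C1 tether, is the α-carbon.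
- The arene comes from 2-hydroxy-3,5-dimethylbenzaldehyde: the C4–C5 bond and gem-dimethyl group by Friedel–Crafts lactonisation with 3-methylbut-2-enoic acid, C1 by Wittig methylenation, the side chain C11–C15 by B-alkyl Suzuki coupling with a stereodefined dienoate.
- Ring order: ring B (aromatic, from the starting material), then a temporary lactone ring (steps 3–6, opened again), then ring A (step 13).

Key step: step 13

Remark: labdane numbering is used for the bicyclic compounds (ring A = C1–C5, C10; ring B = C5–C10; the C10 methyl is β); the target is (5S,6S,7S,10S,13E).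
Remark (assumption): the sense of induction of the magnesium bisoxazoline complex in step 13 cannot be derived from a closely related case; the (S,S)-ligand (2,2′-(propane-2,2-diyl)bis[(4S)-4-tert-butyl-4,5-dihydro-1,3-oxazole], "(S,S)-t-Bu-box") is written, and its antipode is used if the first experiment shows that it favours the (10R)-series.

**Route**

Step 1
Reactants: 1 2-hydroxy-3,5-dimethylbenzaldehyde
Product: 2 2-methoxy-3,5-dimethylbenzaldehyde
Conditions: MeI, K2CO3, DMF, rt
Reagents that add atoms: iodomethane, CI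
Why: Williamson O-methylation of the only acidic hydroxyl, whose oxygen becomes the C7 oxygen; no stereocentre is formed.

Step 2
Reactants: 2 2-methoxy-3,5-dimethylbenzaldehyde
Product: 4 2-methoxy-3,5-dimethylphenol, via aryl formate 3 (not isolated)
Conditions: mCPBA, CH2Cl2, 0 °C → rt; then K2CO3 (cat.), MeOH, rt
Reagents that add atoms: 3-chloroperoxybenzoic acid, OOC(=O)c1cccc(Cl)c1
Why: Baeyer–Villiger (Dakin-type) oxidation, in which the electron-rich o-methoxyaryl group migrates, places the future C6 oxygen on the ring, and methanolysis of the formate frees the phenol; no stereocentre.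

Step 3
Reactants: 4 2-methoxy-3,5-dimethylphenol; 5 3-methylbut-2-enoic acid
Product: 6 8-methoxy-4,4,5,7-tetramethylchroman-2-one
Conditions: MeSO3H, 70 °C
Reagents that add atoms: none
Why: Friedel–Crafts alkylation–lactonisation (the trimethyl-lock lactone synthesis): the tertiary cation attacks C5, the only free position ortho to the phenol, and irreversible closure of the six-membered lactone secures the congested aryl–C4 bond with its gem-dimethyl group; no stereocentre.

Step 4
Reactants: 6 8-methoxy-4,4,5,7-tetramethylchroman-2-one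
Product: 7 6-bromo-8-methoxy-4,4,5,7-tetramethylchroman-2-one
Conditions: Br2, NaOAc, AcOH, rt
Reagents that add atoms: bromine, BrBr
Why: electrophilic aromatic bromination at the single remaining ring position (the future C9), which is para to the ring oxygen and flanked by two methyl groups.

Step 5
Reactants: 7 6-bromo-8-methoxy-4,4,5,7-tetramethylchroman-2-one
Product: 8 6-bromo-8-methoxy-4,4,5,7-tetramethylchroman-2-ol (lactol)
Conditions: i-Bu2AlH, CH2Cl2, −78 °C; aq. potassium sodium tartrate
Reagents that add atoms: none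
Why: partial reduction of the aryl lactone stops at the aluminium hemiacetal at low temperature; the lactol carbon is a racemic stereocentre of no consequence, destroyed in step 6.

Step 6
Reactants: 8 6-bromo-8-methoxy-4,4,5,7-tetramethylchroman-2-ol
Product: 9 4-bromo-2-methoxy-3,5-dimethyl-6-(2-methylpent-4-en-2-yl)phenol
Conditions: Ph3PCH3Br, KOtBu (excess), THF, 0 °C → rt
Reagents that add atoms: methyltriphenylphosphonium bromide, C[P+](c1ccccc1)(c1ccccc1)c1ccccc1.[Br-]
Why: Wittig methylenation of the hydroxy aldehyde in equilibrium with the lactol adds C1 and opens the temporary ring to the free phenol.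

Step 7
Reactants: 9 4-bromo-2-methoxy-3,5-dimethyl-6-(2-methylpent-4-en-2-yl)phenol
Product: 11 4-(3-bromo-6-hydroxy-5-methoxy-2,4-dimethylphenyl)-4-methylpentan-1-ol, via alkylborane 10 (not isolated)
Conditions: 9-BBN, THF, 0 °C → rt; then NaOH, H2O2, 0 °C
Reagents that add atoms: hydrogen peroxide, OO
Why: anti-Markovnikov hydroboration–oxidation of the terminal alkene places the hydroxyl on C1; aryl bromide and phenol are inert.

Step 8
Reactants: 12 but-2-ynoic acid
Product: 13 2-(trimethylsilyl)ethyl but-2-ynoate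
Conditions: 2-(trimethylsilyl)ethanol, DCC, DMAP (cat.), CH2Cl2, 0 °C → rt
Reagents that add atoms: 2-(trimethylsilyl)ethanol, C[Si](C)(C)CCO
Why: Steglich esterification installs a carboxyl protecting group that fluoride removes at the end without touching the acetate and the 3-methylbutanoate.

Step 9
Reactants: 13 2-(trimethylsilyl)ethyl but-2-ynoate
Product: 14 2-(trimethylsilyl)ethyl (2E)-3-methylpenta-2,4-dienoate
Conditions: CH2=CHMgBr, CuI (10 mol %), THF, −78 °C; NH4Cl at −78 °C
Reagents that add atoms: vinylmagnesium bromide, C=C[Mg]Br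
Why: copper-catalysed syn-carbometalation of the ynoate and protonation of the alkenylmetal at −78 °C with retention place the vinyl group trans to the ester, which fixes the later 13E geometry.

Step 10
Reactants: 11 4-(3-bromo-6-hydroxy-5-methoxy-2,4-dimethylphenyl)-4-methylpentan-1-ol; 14 2-(trimethylsilyl)ethyl (2E)-3-methylpenta-2,4-dienoate
Product: 16 2-(trimethylsilyl)ethyl (2E)-5-[4-hydroxy-3-(5-hydroxy-2-methylpentan-2-yl)-5-methoxy-2,6-dimethylphenyl]-3-methylpent-2-enoate, via alkylborane 15 (not isolated)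
Conditions: 14, 9-BBN, THF, 0 °C → rt; then 11, Pd(OAc)2 (5 mol %), SPhos (10 mol %), K3PO4, THF/H2O, 65 °C
Reagents that add atoms: none
Why: B-alkyl Suzuki–Miyaura coupling: 9-BBN adds only to the terminal vinyl group of 14, and the primary alkylborane couples with the doubly ortho-substituted aryl bromide under SPhos ligation, which tolerates the free phenol and alcohol; the E-enoate is untouched.

Step 11
Reactants: 16 (hydroxyalkyl phenol)
Product: 17 2-(trimethylsilyl)ethyl (2E)-5-[3-(5-bromo-2-methylpentan-2-yl)-4-hydroxy-5-methoxy-2,6-dimethylphenyl]-3-methylpent-2-enoate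
Conditions: CBr4, PPh3, CH2Cl2, 0 °C
Reagents that add atoms: carbon tetrabromide, BrC(Br)(Br)Br
Why: the Appel reaction converts the primary alcohol into the radical precursor under neutral conditions, so the phenol neither reacts nor closes an ether ring.

Step 12
Reactants: 17 (bromoalkyl phenol)
Product: 18 2-(trimethylsilyl)ethyl (2E)-5-[5-(5-bromo-2-methylpentan-2-yl)-3,3-dimethoxy-2,6-dimethyl-4-oxocyclohexa-1,5-dien-1-yl]-3-methylpent-2-enoate (o-quinone monoketal)
Conditions: PhI(OAc)2, MeOH, 0 °C
Reagents that add atoms: methanol, CO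
Why: oxidative dearomatisation of a 2-methoxyphenol to the o-quinone monoketal: methanol attacks C7, where the cation is stabilised by the methoxy group, and the fully substituted diene cannot dimerise; the product is achiral.

Step 13
Reactants: 18 (o-quinone monoketal)
Product: 19 2-(trimethylsilyl)ethyl (5S,10S,13E)-7,7-dimethoxy-6-oxolabda-8,13-dien-15-oate (5α-H, trans-fused)
Conditions: Mg(NTf2)2 (1.0 equiv), (S,S)-t-Bu-box (1.1 equiv), CH2Cl2, −78 °C; Bu3SnH (syringe pump), Et3B, air, −78 → −40 °C
Reagents that add atoms: none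
Why: Proposed new method: Bu3Sn• abstracts the bromine atom and the primary C1 radical adds to C10, the β-carbon of the Lewis-acid-activated enone C6(=O)–C5=C10, after which the C5 α-keto radical takes a hydrogen atom from Bu3SnH. The closest known reaction types are the tin hydride 6-endo cyclisation of α-(ω-haloalkyl)enones and the magnesium bisoxazoline-mediated enantioselective radical conjugate addition to α′-oxygenated enones held by two-point binding; neither has been shown on an o-quinone monoketal or for a ligand-controlled quaternary centre. Ring A closes in the 6-endo-trig mode through the single new bond C1–C10. C10 is controlled by the chiral magnesium complex, which chelates the C6 carbonyl oxygen and one of the two enantiotopic ketal oxygens on C7 and thereby blocks one face of the planar dienone so that the tether reaches C10 from the other; C5 is controlled by the substrate, hydrogen being delivered anti to the now syn-axial C10 and C4 methyl groups, which gives the trans ring fusion. The step needs 6-endo over 5-exo attack (secured by the polarity of the enone and by the quaternary C4, which would otherwise sit next to a second quaternary centre), cyclisation faster than reduction of the C1 radical (slow addition of the stannane) and no epimerisation at C5 (neutral conditions, direct use in step 14).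

Step 14
Reactants: 19 (keto ketal)
Product: 21 2-(trimethylsilyl)ethyl (5S,6S,10S,13E)-6β-hydroxy-7-oxolabda-8,13-dien-15-oate, via hydroxy ketal 20 (not isolated)
Conditions: NaBH4, CeCl3·7H2O, MeOH/THF, −20 °C; then 1 M aq. HCl, THF, 0 °C → rt
Reagents that add atoms: water, O
Why: Luche-type borohydride reduction, in which hydride reaches C6 from the α-face because the β-face is closed by the syn-axial methyl groups on C10 and C4, gives the axial 6β-alcohol and locks C5; aqueous acid then hydrolyses the dimethyl ketal to the conjugated C7 ketone.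

Step 15
Reactants: 21 (6β-hydroxy enone)
Product: 22 2-(trimethylsilyl)ethyl (5S,6S,7S,10S,13E)-6β,7α-dihydroxylabda-8,13-dien-15-oate
Conditions: Me4NBH(OAc)3, MeCN/AcOH, −20 °C
Reagents that add atoms: none
Why: hydroxyl-directed Evans–Saksena reduction: the borohydride bound to the 6β-oxygen delivers hydride to the β-face of C7, which sets the 7α-hydroxyl trans to the 6β-hydroxyl.

Step 16
Reactants: 22 (6β,7α-diol)
Product: 23 2-(trimethylsilyl)ethyl (5S,6S,7S,10S,13E)-6β-hydroxy-7α-(3-methylbutanoyloxy)labda-8,13-dien-15-oate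
Conditions: 3-methylbutanoyl chloride, pyridine, DMAP (cat.), CH2Cl2, −20 → 0 °C
Reagents that add atoms: 3-methylbutanoyl chloride, CC(C)CC(=O)Cl
Why: site-selective esterification: the allylic 7α-hydroxyl is open on the α-face, whereas the 6β-hydroxyl is 1,3-diaxial to two methyl groups; the trans-diaxial arrangement excludes acyl migration.

Step 17
Reactants: 23 (7α-monoester)
Product: 24 2-(trimethylsilyl)ethyl (5S,6S,7S,10S,13E)-6β-acetoxy-7α-(3-methylbutanoyloxy)labda-8,13-dien-15-oate
Conditions: Ac2O, DMAP, Et3N, CH2Cl2, 40 °C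
Reagents that add atoms: acetic anhydride, CC(=O)OC(C)=O
Why: DMAP-catalysed acetylation under forcing but non-acidic conditions acylates the hindered axial 6β-hydroxyl with retention.

Step 18
Reactants: 24 (silylethyl ester)
Product: 25 (5S,6S,7S,10S,13E)-6β-acetoxy-7α-(3-methylbutanoyloxy)labda-8,13-dien-15-oic acid (CNP0328312.2)
Conditions: Bu4NF, THF, 0 °C → rt; aq. NH4Cl
Reagents that add atoms: none
Why: fluoride-induced β-elimination of the 2-(trimethylsilyl)ethyl ester frees the acid under conditions that leave the acetate, the allylic 3-methylbutanoate and the 13E alkene unchanged.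

**Compound list**

1 | 2-hydroxy-3,5-dimethylbenzaldehyde | Cc1cc(C)c(O)c(C=O)c1 | starting material
2 | 2-methoxy-3,5-dimethylbenzaldehyde | COc1c(C)cc(C)cc1C=O | intermediate
3 | 2-methoxy-3,5-dimethylphenyl formate | COc1c(C)cc(C)cc1OC=O | intermediate (not isolated)
4 | 2-methoxy-3,5-dimethylphenol | COc1c(C)cc(C)cc1O | intermediate
5 | 3-methylbut-2-enoic acid | CC(C)=CC(=O)O | starting material
6 | 8-methoxy-4,4,5,7-tetramethylchroman-2-one | COc1c(C)cc(C)c2c1OC(=O)CC2(C)C | intermediate
7 | 6-bromo-8-methoxy-4,4,5,7-tetramethylchroman-2-one | COc1c(C)c(Br)c(C)c2c1OC(=O)CC2(C)C | intermediate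
8 | 6-bromo-8-methoxy-4,4,5,7-tetramethylchroman-2-ol (racemic lactol) | COc1c(C)c(Br)c(C)c2c1OC(O)CC2(C)C | intermediate
9 | 4-bromo-2-methoxy-3,5-dimethyl-6-(2-methylpent-4-en-2-yl)phenol | COc1c(C)c(Br)c(C)c(C(C)(C)CC=C)c1O | intermediate
10 | 9-[4-(3-bromo-6-hydroxy-5-methoxy-2,4-dimethylphenyl)-4-methylpentyl]-9-borabicyclo[3.3.1]nonane | COc1c(C)c(Br)c(C)c(C(C)(C)CCCB2C3CCCC2CCC3)c1O | intermediate (not isolated)
11 | 4-(3-bromo-6-hydroxy-5-methoxy-2,4-dimethylphenyl)-4-methylpentan-1-ol | COc1c(C)c(Br)c(C)c(C(C)(C)CCCO)c1O | intermediate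
12 | but-2-ynoic acid | CC#CC(=O)O | starting material
13 | 2-(trimethylsilyl)ethyl but-2-ynoate | CC#CC(=O)OCC[Si](C)(C)C | intermediate
14 | 2-(trimethylsilyl)ethyl (2E)-3-methylpenta-2,4-dienoate | C=C/C(C)=C/C(=O)OCC[Si](C)(C)C | intermediate
15 | 2-(trimethylsilyl)ethyl (2E)-5-(9-borabicyclo[3.3.1]nonan-9-yl)-3-methylpent-2-enoate | C[Si](C)(C)CCOC(=O)/C=C(C)/CCB1C2CCCC1CCC2 | intermediate (not isolated)
16 | 2-(trimethylsilyl)ethyl (2E)-5-[4-hydroxy-3-(5-hydroxy-2-methylpentan-2-yl)-5-methoxy-2,6-dimethylphenyl]-3-methylpent-2-enoate | COc1c(C)c(CC/C(C)=C/C(=O)OCC[Si](C)(C)C)c(C)c(C(C)(C)CCCO)c1O | intermediate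
17 | 2-(trimethylsilyl)ethyl (2E)-5-[3-(5-bromo-2-methylpentan-2-yl)-4-hydroxy-5-methoxy-2,6-dimethylphenyl]-3-methylpent-2-enoate | COc1c(C)c(CC/C(C)=C/C(=O)OCC[Si](C)(C)C)c(C)c(C(C)(C)CCCBr)c1O | intermediate
18 | 2-(trimethylsilyl)ethyl (2E)-5-[5-(5-bromo-2-methylpentan-2-yl)-3,3-dimethoxy-2,6-dimethyl-4-oxocyclohexa-1,5-dien-1-yl]-3-methylpent-2-enoate | COC1(OC)C(C)=C(CC/C(C)=C/C(=O)OCC[Si](C)(C)C)C(C)=C(C(C)(C)CCCBr)C1=O | intermediate
19 | 2-(trimethylsilyl)ethyl (5S,10S,13E)-7,7-dimethoxy-6-oxolabda-8,13-dien-15-oate | O=C1C(OC)(OC)C(C)=C(CC/C(C)=C/C(=O)OCC[Si](C)(C)C)[C@@]2(C)CCCC(C)(C)[C@H]12 | intermediate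
20 | 2-(trimethylsilyl)ethyl (5S,6S,10S,13E)-6β-hydroxy-7,7-dimethoxylabda-8,13-dien-15-oate | O[C@@H]1C(OC)(OC)C(C)=C(CC/C(C)=C/C(=O)OCC[Si](C)(C)C)[C@@]2(C)CCCC(C)(C)[C@H]12 | intermediate (not isolated)
21 | 2-(trimethylsilyl)ethyl (5S,6S,10S,13E)-6β-hydroxy-7-oxolabda-8,13-dien-15-oate | O[C@@H]1C(=O)C(C)=C(CC/C(C)=C/C(=O)OCC[Si](C)(C)C)[C@@]2(C)CCCC(C)(C)[C@H]12 | intermediate
22 | 2-(trimethylsilyl)ethyl (5S,6S,7S,10S,13E)-6β,7α-dihydroxylabda-8,13-dien-15-oate | O[C@@H]1[C@@H](O)C(C)=C(CC/C(C)=C/C(=O)OCC[Si](C)(C)C)[C@@]2(C)CCCC(C)(C)[C@H]12 | intermediate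
23 | 2-(trimethylsilyl)ethyl (5S,6S,7S,10S,13E)-6β-hydroxy-7α-(3-methylbutanoyloxy)labda-8,13-dien-15-oate | O[C@@H]1[C@@H](OC(=O)CC(C)C)C(C)=C(CC/C(C)=C/C(=O)OCC[Si](C)(C)C)[C@@]2(C)CCCC(C)(C)[C@H]12 | intermediate
24 | 2-(trimethylsilyl)ethyl (5S,6S,7S,10S,13E)-6β-acetoxy-7α-(3-methylbutanoyloxy)labda-8,13-dien-15-oate | CC(=O)O[C@@H]1[C@@H](OC(=O)CC(C)C)C(C)=C(CC/C(C)=C/C(=O)OCC[Si](C)(C)C)[C@@]2(C)CCCC(C)(C)[C@H]12 | intermediate
25 | (5S,6S,7S,10S,13E)-6β-acetoxy-7α-(3-methylbutanoyloxy)labda-8,13-dien-15-oic acid | CC(=O)O[C@@H]1[C@@H](OC(=O)CC(C)C)C(C)=C(CC/C(C)=C/C(=O)O)[C@@]2(C)CCCC(C)(C)[C@H]12 | target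

**Step count and risks**

Total step count: 18. Longest linear sequence: 16 steps (steps 1–7 and 10–18).

Steps most likely to fail:

Step 13 (Proposed new method). The chiral magnesium complex may discriminate the two faces of the planar dienone poorly, or the Lewis acid may ionise the ketal before the radical chain starts, so that the bicycle forms with low enantiomeric purity. The fallback uses known chemistry and sets out from 18. The cyclisation is run without Lewis acid (Bu3SnH by syringe pump, AIBN, benzene, 80 °C) and should give the racemic trans-fused keto ketal F1. Transketalisation with (2R,3R)-2,3-bis(trimethylsilyloxy)butane and catalytic Me3SiOTf (CH2Cl2, −78 °C) converts it into two diastereomeric spiro-dioxolanes, the (5S,10S)-dioxolane F2 and the (5R,10R)-dioxolane F3, which are separated by chromatography. F2 is reduced (NaBH4, CeCl3·7H2O, MeOH, −20 °C) to the 6β-hydroxy dioxolane F4, and 1 M aq. HCl in THF hydrolyses the ketal, so that the route is rejoined at 21.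

Step 17. Acylation of the 6β-hydroxyl, which is 1,3-diaxial to the C10 and C4 methyl groups, may stall, and harsher conditions may ionise the allylic C7 ester with loss of the C7 configuration. The fallback sets out from 20, isolated this time by a neutral work-up after the borohydride stage of step 14. At this stage, where no allylic ester is present, the alcohol is acetylated under forcing conditions (Ac2O, DMAP, pyridine, 80 °C) to the 6β-acetoxy ketal F5. Hydrolysis (1 M aq. HCl, THF) gives the 6β-acetoxy enone F6. Luche reduction (NaBH4, CeCl3·7H2O, MeOH, −40 °C; hydride from the α-face, anti to the axial C6–O bond) gives the 7β-alcohol F7. A Mitsunobu reaction with 3-methylbutanoic acid (PPh3, DIAD, toluene, 0 °C → rt) inverts C7 and rejoins the route at 24.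

Step 10. Once the phenol is deprotonated by the base that the boron coupling needs, oxidative addition to the electron-rich, doubly ortho-substituted aryl bromide may become so slow that protodeboronation of the alkylborane takes over. The fallback sets out from 14 (with 11 as coupling partner). Hydroboration of 14 with 9-BBN followed by oxidation (NaBO3·4H2O, THF/H2O) gives the primary alcohol F8. Iodination (I2, PPh3, imidazole, CH2Cl2) gives the iodide F9. Zinc insertion (Zn, LiCl, THF) gives the alkylzinc iodide F10, which is used in excess in a base-free Negishi coupling with 11 (Pd(OAc)2, SPhos, THF, rt → 50 °C) and rejoins the route at 16.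

**Further compounds**

F1 | step 13 | racemic 2-(trimethylsilyl)ethyl (13E)-7,7-dimethoxy-6-oxolabda-8,13-dien-15-oate (trans-fused; both enantiomers) | O=C1C(OC)(OC)C(C)=C(CC/C(C)=C/C(=O)OCC[Si](C)(C)C)[C@@]2(C)CCCC(C)(C)[C@H]12.O=C1C(OC)(OC)C(C)=C(CC/C(C)=C/C(=O)OCC[Si](C)(C)C)[C@]2(C)CCCC(C)(C)[C@@H]12
F2 | step 13 | (5S,10S)-6-oxo 7-spiro-[(4R,5R)-4,5-dimethyl-1,3-dioxolane] analogue of 19 | O=C1C2(O[C@H](C)[C@@H](C)O2)C(C)=C(CC/C(C)=C/C(=O)OCC[Si](C)(C)C)[C@@]3(C)CCCC(C)(C)[C@H]13
F3 | step 13 | (5R,10R)-6-oxo 7-spiro-[(4R,5R)-4,5-dimethyl-1,3-dioxolane] diastereomer | O=C1C2(O[C@H](C)[C@@H](C)O2)C(C)=C(CC/C(C)=C/C(=O)OCC[Si](C)(C)C)[C@]3(C)CCCC(C)(C)[C@@H]13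
F4 | step 13 | (5S,6S,10S)-6β-hydroxy 7-spiro-[(4R,5R)-4,5-dimethyl-1,3-dioxolane] analogue of 20 | O[C@@H]1C2(O[C@H](C)[C@@H](C)O2)C(C)=C(CC/C(C)=C/C(=O)OCC[Si](C)(C)C)[C@@]3(C)CCCC(C)(C)[C@H]13
F5 | step 17 | 2-(trimethylsilyl)ethyl (5S,6S,10S,13E)-6β-acetoxy-7,7-dimethoxylabda-8,13-dien-15-oate | CC(=O)O[C@@H]1C(OC)(OC)C(C)=C(CC/C(C)=C/C(=O)OCC[Si](C)(C)C)[C@@]2(C)CCCC(C)(C)[C@H]12
F6 | step 17 | 2-(trimethylsilyl)ethyl (5S,6S,10S,13E)-6β-acetoxy-7-oxolabda-8,13-dien-15-oate | CC(=O)O[C@@H]1C(=O)C(C)=C(CC/C(C)=C/C(=O)OCC[Si](C)(C)C)[C@@]2(C)CCCC(C)(C)[C@H]12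
F7 | step 17 | 2-(trimethylsilyl)ethyl (5S,6S,7R,10S,13E)-6β-acetoxy-7β-hydroxylabda-8,13-dien-15-oate | CC(=O)O[C@@H]1[C@H](O)C(C)=C(CC/C(C)=C/C(=O)OCC[Si](C)(C)C)[C@@]2(C)CCCC(C)(C)[C@H]12
F8 | step 10 | 2-(trimethylsilyl)ethyl (2E)-5-hydroxy-3-methylpent-2-enoate | C[Si](C)(C)CCOC(=O)/C=C(C)/CCO
F9 | step 10 | 2-(trimethylsilyl)ethyl (2E)-5-iodo-3-methylpent-2-enoate | C[Si](C)(C)CCOC(=O)/C=C(C)/CCI
F10 | step 10 | [(3E)-3-methyl-5-oxo-5-[2-(trimethylsilyl)ethoxy]pent-3-en-1-yl]zinc iodide | C[Si](C)(C)CCOC(=O)/C=C(C)/CC[Zn]I
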